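**Retrosynthetic overview**
- Target 23 comes from C8 alcohol 21 by tigloylation. The cyclobutane in 21 is closed at C2–C7: the γ-carbon of a dienol silyl ether opens a C7–C8 oxirane (4-exo). This stands in for the himachalyl → longipinyl cation step and fixes C2, C7 and the C8–O bond.
- Enone-oxirane 18 comes from cis-himachalenone 14. Its seven-membered ring is closed at C1–C11 by a tertiary C11 radical, made from a 10,11-oxirane, adding 7-endo to enone carbon C1. This stands in for the 1,11-closure and delivers C10–OH.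
- Bisabolane dienone 12 comes from Z-vinyl iodide 10 and iodoenone 5. The six-membered ring is closed at C1–C6 by aldol condensation of a crotonaldehyde/acetoacetate adduct.
- Ring order is six (C1–C6), then seven (C1–C11), then four (C2–C7). These are the three bonds the cyclase makes, and C1 reacts first as an aldehyde carbon and then as an enone β-carbon.

Assumption: atoms carry farnesyl numbers. The six-membered ring is C1–C6 (C5 = ketone, C3 bears C15). The seven-membered ring is C1, C6, C7–C11 (C14 on C7, C12/C13 on C11, tiglate on C8, isovalerate on C10). The D-fructose-derived Shi ketone is taken to give the (10R)-oxirane, as with other 2-methyl-2-alkenes.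

Step 1
Reactants: 1 (E)-crotonaldehyde; 2 tert-butyl acetoacetate
Product: 4 (S)-5-methylcyclohex-2-en-1-one, via Michael adduct 3 (not isolated)
Conditions: (R)-2-{bis[3,5-bis(trifluoromethyl)phenyl](trimethylsilyloxy)methyl}pyrrolidine (10 mol%), toluene, rt; then TsOH·H2O (20 mol%), 80 °C
Reagents that add atoms: none
Why: Iminium-catalysed Michael addition, in which the (R)-catalyst shields one face of the enal and sets (3S), is followed by acid-induced ester cleavage, decarboxylation and intramolecular aldol condensation that closes the six-membered ring at C1=C6 (organocatalytic Robinson-type annulation).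

Step 2
Reactants: 4 (S)-5-methylcyclohex-2-en-1-one
Product: 5 (S)-2-iodo-5-methylcyclohex-2-en-1-one
Conditions: I2 (1.5 equiv), pyridine–CH2Cl2, 0 °C → rt
Reagents that add atoms: iodine, II
Why: Johnson α-iodination of an enone (pyridine addition, iodination of the enolate, elimination) puts the coupling handle on C6 and leaves C3 untouched.

Step 3
Reactants: 6 4-methylpent-3-en-1-ol; 7 ethyltriphenylphosphonium iodide
Product: 10 (Z)-2-iodo-6-methylhepta-2,5-diene, via 4-methylpent-3-enal 8 (not isolated), via (1-iodoethyl)triphenylphosphonium iodide 9 (not isolated)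
Conditions: 6, Dess–Martin periodinane, CH2Cl2, 0 °C (solution of 8 used at once); 7, n-BuLi, THF, rt; I2, −78 °C; NaHMDS, −20 °C; then 8, −78 °C → rt
Reagents that add atoms: iodine, II
Why: The Stork–Zhao-type Wittig reaction of the α-iodoethylidene ylide with an aliphatic aldehyde gives the trisubstituted vinyl iodide with iodine cis to the chain (Z), which is the geometry a cycloheptene needs later, and the labile β,γ-unsaturated aldehyde is never stored.

Step 4
Reactants: 10 (Z)-2-iodo-6-methylhepta-2,5-diene; 5 (S)-2-iodo-5-methylcyclohex-2-en-1-one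
Product: 12 (S)-5-methyl-2-[(2Z)-6-methylhepta-2,5-dien-2-yl]cyclohex-2-en-1-one, via alkenylzinc bromide 11 (not isolated)
Conditions: 10, t-BuLi (2 equiv), Et2O, −78 °C; ZnBr2, THF, → 0 °C; 5, Pd(PPh3)4 (5 mol%), THF–DMF, rt
Reagents that add atoms: none
Why: Negishi coupling of an alkenylzinc with an α-iodoenone on zerovalent palladium forms C6–C7 with retention of the Z geometry and tolerates the ketone.

Step 5
Reactants: 12 (S)-5-methyl-2-[(2Z)-6-methylhepta-2,5-dien-2-yl]cyclohex-2-en-1-one
Product: 13 (S)-2-{(2Z)-4-[(2R)-3,3-dimethyloxiran-2-yl]but-2-en-2-yl}-5-methylcyclohex-2-en-1-one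
Conditions: D-fructose-derived Shi ketone (30 mol%), Oxone (1.3 equiv), K2CO3, Bu4NHSO4, MeCN–dimethoxymethane/aq. borate buffer, 0 °C
Reagents that add atoms: potassium peroxymonosulfate (Oxone), [K+].[O-]S(=O)(=O)OO
Why: Shi asymmetric epoxidation (chiral dioxirane, spiro transition state) attacks only the isolated electron-rich C10=C11 bond, since the enone and the conjugated hindered C7=C8 bond are much slower, and sets (10R) by reagent control.

Step 6
Reactants: 13 (S)-2-{(2Z)-4-[(2R)-3,3-dimethyloxiran-2-yl]but-2-en-2-yl}-5-methylcyclohex-2-en-1-one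
Product: 14 (1S,3S,6R,10R)-10-hydroxyhimachal-7-en-5-one (cis-fused; H-1/H-6 cis; 3-methyl trans to C11)
Conditions: Cp2TiCl2 (20 mol%), Mn dust (2 equiv), 2,4,6-collidine·HCl (2.5 equiv), THF (0.005 M), rt, slow addition of 13
Reagents that add atoms: none
Why: Reductive oxirane opening by trivalent titanium (Nugent–RajanBabu/Gansäuer) gives the long-lived tertiary C11 radical, which adds 7-endo-trig (Giese) to C1 anti to the C3 methyl, and the titanium dienolate is protonated kinetically at C6 from the H-1 face, giving the cis fusion and keeping C7=C8 out of conjugation.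

Step 7
Reactants: 14 (1S,3S,6R,10R)-10-hydroxyhimachal-7-en-5-one; 15 isovaleryl chloride
Product: 16 (1S,3S,6R,10R)-10-isovaleryloxyhimachal-7-en-5-one
Conditions: pyridine, DMAP (10 mol%), CH2Cl2, 0 °C → rt
Reagents that add atoms: none
Why: DMAP-catalysed acylation of the only hydroxyl group installs the first ester under conditions too mild to conjugate the β,γ-enone.

Step 8
Reactants: 16 (1S,3S,6R,10R)-10-isovaleryloxyhimachal-7-en-5-one
Product: 17 (1S,3S,6R,7S,8R,10R)-7,8-epoxy-10-isovaleryloxyhimachalan-5-one
Conditions: mCPBA (1.1 equiv), Na2HPO4, CH2Cl2, 0 °C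
Reagents that add atoms: mCPBA, OOC(=O)c1cccc(Cl)c1
Why: Prilezhaev epoxidation of the only alkene takes place on the convex face carrying H-1 and H-6, because the other face is covered by the six-membered ring and the C10 ester, which sets (8R) and puts the oxygen anti to C2.

Step 9
Reactants: 17 (1S,3S,6R,7S,8R,10R)-7,8-epoxy-10-isovaleryloxyhimachalan-5-one
Product: 18 (1S,6R,7S,8R,10R)-7,8-epoxy-10-isovaleryloxyhimachal-3-en-5-one
Conditions: LDA (1.1 equiv), THF, −78 °C; PhS(Cl)=N-t-Bu (1.2 equiv), −78 °C
Reagents that add atoms: none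
Why: Mukaiyama one-pot dehydrogenation works because kinetic deprotonation takes the open C4 methylene rather than the hindered tertiary H-6, and the sulfinimidoyl adduct eliminates at −78 °C to the C3=C4 enone, erasing the relay centre C3.

Step 10
Reactants: 18 (1S,6R,7S,8R,10R)-7,8-epoxy-10-isovaleryloxyhimachal-3-en-5-one
Product: 21 (1S,2R,6R,7R,8R,10R)-8-hydroxy-10-isovaleryloxylongipin-3-en-5-one, via silyl dienol ether 19 (not isolated), via trimethylsilyl ether 20 (not isolated)
Conditions: TMSOTf (2.5 equiv), Et3N (1.3 equiv), CH2Cl2, −78 → −30 °C; then 1 M aq. HCl–THF, 0 °C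
Reagents that add atoms: none
Why: Proposed new method: soft enolisation away from the buried H-6 gives the linear dienol ether; surplus TMSOTf loosens the tertiary C7–O bond, and the γ-carbon C2, which the cis fusion holds on the face opposite the oxirane oxygen, attacks C7 with inversion (4-exo-tet). Silyl loss gives the conjugated enone at once, so no free pinyl-type cation can rearrange or reopen; attack by C4 would give a more strained cyclobutanone, and the exocyclic dienol isomer could only form a bridgehead alkene. The closest known reactions are epoxide-initiated cation–olefin cyclisations terminated by enol silanes, γ-selective SN1 alkylation of silyl dienol ethers (vinylogous Mukaiyama), and the Stork epoxynitrile closure of cyclobutanes.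

Step 11
Reactants: 21 (1S,2R,6R,7R,8R,10R)-8-hydroxy-10-isovaleryloxylongipin-3-en-5-one; 22 tigloyl chloride
Product: 23 target CNP0194415.1 (8-tigloyloxy-10-isovaleryloxylongipin-3-en-5-one)
Conditions: 22 (3 equiv), pyridine, DMAP (20 mol%), ClCH2CH2Cl, 60 °C
Reagents that add atoms: none
Why: DMAP-catalysed acylation of the hindered C8 alcohol with the configurationally stable (E)-acid chloride completes the diester without touching any stereocentre.

**Compound list**
1 | (E)-crotonaldehyde | C/C=C/C=O | starting material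
2 | tert-butyl acetoacetate | CC(=O)CC(=O)OC(C)(C)C | starting material
3 | tert-butyl (3S)-2-acetyl-3-methyl-5-oxopentanoate (C2 epimers) | CC(=O)C(C(=O)OC(C)(C)C)[C@@H](C)CC=O | intermediate
4 | (S)-5-methylcyclohex-2-en-1-one | C[C@H]1CC=CC(=O)C1 | intermediate
5 | (S)-2-iodo-5-methylcyclohex-2-en-1-one | C[C@H]1CC=C(I)C(=O)C1 | intermediate
6 | 4-methylpent-3-en-1-ol | CC(C)=CCCO | starting material
7 | ethyltriphenylphosphonium iodide | CC[P+](c1ccccc1)(c1ccccc1)c1ccccc1.[I-] | starting material
8 | 4-methylpent-3-enal | CC(C)=CCC=O | intermediate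
9 | (1-iodoethyl)triphenylphosphonium iodide | CC(I)[P+](c1ccccc1)(c1ccccc1)c1ccccc1.[I-] | intermediate
10 | (Z)-2-iodo-6-methylhepta-2,5-diene | C/C(I)=C/CC=C(C)C | intermediate
11 | [(2Z)-6-methylhepta-2,5-dien-2-yl]zinc bromide | C/C([Zn]Br)=C/CC=C(C)C | intermediate
12 | (S)-5-methyl-2-[(2Z)-6-methylhepta-2,5-dien-2-yl]cyclohex-2-en-1-one | C/C(=C/CC=C(C)C)C1=CC[C@H](C)CC1=O | intermediate
13 | (S)-2-{(2Z)-4-[(2R)-3,3-dimethyloxiran-2-yl]but-2-en-2-yl}-5-methylcyclohex-2-en-1-one | C/C(=C/C[C@H]1OC1(C)C)C1=CC[C@H](C)CC1=O | intermediate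
14 | (1S,3S,6R,10R)-10-hydroxyhimachal-7-en-5-one, cis-fused | CC1=CC[C@@H](O)C(C)(C)[C@H]2C[C@H](C)CC(=O)[C@@H]12 | intermediate
15 | isovaleryl chloride | CC(C)CC(=O)Cl | starting material
16 | (1S,3S,6R,10R)-10-isovaleryloxyhimachal-7-en-5-one | CC1=CC[C@@H](OC(=O)CC(C)C)C(C)(C)[C@H]2C[C@H](C)CC(=O)[C@@H]12 | intermediate
17 | (1S,3S,6R,7S,8R,10R)-7,8-epoxy-10-isovaleryloxyhimachalan-5-one | C[C@@]12O[C@@H]1C[C@@H](OC(=O)CC(C)C)C(C)(C)[C@H]1C[C@H](C)CC(=O)[C@H]12 | intermediate
18 | (1S,6R,7S,8R,10R)-7,8-epoxy-10-isovaleryloxyhimachal-3-en-5-one | C[C@@]12O[C@@H]1C[C@@H](OC(=O)CC(C)C)C(C)(C)[C@H]1CC(C)=CC(=O)[C@H]12 | intermediate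
19 | 5-trimethylsilyloxy-2,4-diene (linear dienol ether) of 18 | C[C@@]12O[C@@H]1C[C@@H](OC(=O)CC(C)C)C(C)(C)[C@H]1C=C(C)C=C(O[Si](C)(C)C)[C@H]12 | intermediate
20 | 8-O-trimethylsilyl ether of 21 | C[Si](C)(C)O[C@@H]1C[C@@H](OC(=O)CC(C)C)C(C)(C)[C@@H]2[C@H]3C(=O)C=C(C)[C@@H]2[C@]31C | intermediate
21 | (1S,2R,6R,7R,8R,10R)-8-hydroxy-10-isovaleryloxylongipin-3-en-5-one | O[C@@H]1C[C@@H](OC(=O)CC(C)C)C(C)(C)[C@@H]2[C@H]3C(=O)C=C(C)[C@@H]2[C@]31C | intermediate
22 | tigloyl chloride, (E)-2-methylbut-2-enoyl chloride | C/C=C(\C)C(=O)Cl | starting material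
23 | CNP0194415.1 | C/C=C(\C)C(=O)O[C@@H]1C[C@@H](OC(=O)CC(C)C)C(C)(C)[C@@H]2[C@H]3C(=O)C=C(C)[C@@H]2[C@]31C | target

**Totals**
- Total step count: 11.
- Longest linear sequence: 10 (steps 1, 2, 4–11).

**Steps most likely to fail**

Step 10 (cyclobutane closure). The risks are three:
- enolisation through H-6, which opens the β,γ-oxirane to a γ-hydroxy dienone;
- a 1,2-hydride shift to the 8-ketone;
- attack through C4 instead of C2.

The fallback sets out from 18 and returns at 21. It makes the same C2–C7 bond with reversed polarity. BF3·OEt2 converts the oxirane by hydride shift into 10-isovaleryloxyhimachal-3-ene-5,8-dione F4. Wohl–Ziegler bromination (NBS, AIBN) gives the 2-bromo dione F5, with bromine on the face of H-1. KOt-Bu closes the ring by intramolecular alkylation of the more substituted C7 enolate, the classical keto-halide cyclobutane closure, to 10-isovaleryloxylongipin-3-ene-5,8-dione F6. NaBH4 at −40 °C reduces the saturated 8-ketone faster than the enone and gives 21. If the 8-epimer forms instead, Mitsunobu inversion with tiglic acid leads directly to 23.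

Step 6 (7-endo radical closure). The risks are disproportionation or deoxygenation of the β-titanoxy radical before the slow cyclisation, and γ-protonation of the dienolate. The fallback sets out from 13 and returns at 16. It makes the C11 radical from an alkene by hydrogen-atom transfer instead. Al(Oi-Pr)3 in hot toluene isomerises the oxirane to the allylic alcohol (S)-2-[(2Z,5R)-5-hydroxy-6-methylhepta-2,6-dien-2-yl]-5-methylcyclohex-2-en-1-one F1. Isovaleryl chloride/pyridine gives its isovalerate F2. Fe(acac)3/PhSiH3 in EtOH at 60 °C (reductive olefin coupling) then generates the same tertiary radical from the 1,1-disubstituted alkene and closes C1–C11 to ester 16.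

Step 9 (dehydrogenation next to the oxirane). The risk is that any deprotonation at C6 opens the oxirane irreversibly. The fallback sets out from 16 and returns at 18. The order is inverted so that no enolate ever sits beside an oxirane. Base-free aerobic dehydrogenation of 16 with Pd(O2CCF3)2/DMSO under O2 gives 10-isovaleryloxyhimachala-3,7-dien-5-one F3. mCPBA then epoxidises only the isolated C7=C8 bond, on the same convex face, to give 18.

Further compounds
F1 | step 6 | (S)-2-[(2Z,5R)-5-hydroxy-6-methylhepta-2,6-dien-2-yl]-5-methylcyclohex-2-en-1-one | C/C(=C/C[C@@H](O)C(C)=C)C1=CC[C@H](C)CC1=O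
F2 | step 6 | isovalerate of F1 | C/C(=C/C[C@@H](OC(=O)CC(C)C)C(C)=C)C1=CC[C@H](C)CC1=O
F3 | step 9 | (1S,6R,10R)-10-isovaleryloxyhimachala-3,7-dien-5-one | CC1=CC[C@@H](OC(=O)CC(C)C)C(C)(C)[C@H]2CC(C)=CC(=O)[C@@H]12
F4 | step 10 | (1S,6R,10R)-10-isovaleryloxyhimachal-3-ene-5,8-dione (C7 epimers) | CC1C(=O)C[C@@H](OC(=O)CC(C)C)C(C)(C)[C@H]2CC(C)=CC(=O)[C@@H]12
F5 | step 10 | 2-bromo derivative of F4 (Br cis to H-1) | CC1C(=O)C[C@@H](OC(=O)CC(C)C)C(C)(C)[C@H]2[C@H](Br)C(C)=CC(=O)[C@@H]12
F6 | step 10 | (1S,2R,6R,7R,10R)-10-isovaleryloxylongipin-3-ene-5,8-dione | O=C1C[C@@H](OC(=O)CC(C)C)C(C)(C)[C@@H]2[C@H]3C(=O)C=C(C)[C@@H]2[C@]31C
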